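At the same 0.25 M of coupling partner, the spring run falls to 3.1% starting material by 12.0 h, while the autumn run stalls at 32.1%. I therefore watch [coupling partner], which acts here as the limiting reagent in the making.

| flask | starting material | coupling partner | remark | time |
|---|---|---|---|---|
| spring | 0.050 M | 0.25 M | run made earlier |  |
| autumn | 0.20 M | 0.25 M | run made earlier |  |
| summer | 0.10 M | 0.12 M | run made earlier |  |
| flask | 0.10 M | 0.250 M |  | 20 h |

| run | time / h | starting material / % | mono adduct / % |
|---|---|---|---|
| spring | 2.00 | 43.9 | 32.2 |
| spring | 4.00 | 21.5 | 29.4 |
| spring | 6.00 | 10.8 | 21.9 |
| spring | 8.00 | 9.4 | 15.6 |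
| spring | 10.0 | 5.2 | 10.5 |
| spring | 12.0 | 3.1 | 9.8 |
| autumn | 1.00 | 69.7 | 25.4 |
| autumn | 1.50 | 58.3 | 28.5 |
| autumn | 2.50 | 48.4 | 34.8 |
| autumn | 4.00 | 40.7 | 33.5 |
| autumn | 8.00 | 33.5 | 32.8 |
| autumn | 12.0 | 32.1 | 31.6 |
| summer | 1.00 | 80.7 | 16.7 |
| summer | 3.00 | 60.1 | 29.3 |
| summer | 6.00 | 44.3 | 34.1 |
| summer | 8.00 | 41.1 | 32.8 |
| summer | 12.0 | 36.4 | 31.8 |

(scatter of a reading: 1 percentage point)

- the analysis behind the earlier runs scatters by 1 percentage point, standard deviation

- the starting material standing at 20 h, as a percentage of the starting material charged
- the mono adduct standing at 20 h, as a percentage of the starting material charged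
- the bis adduct standing at 20 h, as a percentage of the starting material charged
- the triple product standing at 20 h, as a percentage of the starting material charged

The first summer reading gives a loss constant of 0.447 /h when scaled to the flask's charge of coupling partner. Multiplied by the time, this gives the partner clock θ, 8.93 for the flask.

There are two extreme versions of the flask. If [coupling partner] held at its charge, the decay would be pseudo-first-order and exp(−θ) would leave 0.0132% starting material. If the partner's share fell in step with the share of starting material, the decay would be second-order and 1/(1+θ) would leave 10.1%.

Counting the whole partner charge as used, the autumn stall cost 1.84 partners per starting material converted. That is less than the flask's 2.50 per starting material charged, so at that cost the partner's share runs ahead of the share of starting material, and I put the flask below 10.1%. I place it near that figure because the cost was read at 67.9% conversion and the flask goes deeper. The readings show no bis adduct or triple product, so I reckon only the starting material.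

The forecast gives 7.5% starting material, 15% mono adduct, 12.5% bis adduct and 65% triple product, with “each step taking one coupling partner”.

At 20 h the flask holds 7.55% starting material, 15.7% mono adduct, 1.02% bis adduct and 4.32% triple product.

    starting material + coupling partner → mono adduct (k = 5.20 × 10⁻⁴ /M/s)
    coupling partner + mono adduct → bis adduct (k = 6.10 × 10⁻⁴ /M/s)
    coupling partner + bis adduct → triple product (k = 0.00150 /M/s)
    coupling partner + triple product → tetra adduct (k = 0.00100 /M/s)
    bis adduct → side product (k = 1.70 × 10⁻⁴ /s)

The flask's starting material stands below 10.1%. The flask's partner share led at 10.0 h, 17.8% against 12.9%, but at 20 h it is 7.4%, under the 7.6% of starting material. A neighbour flask with the same charges, read at 3.0 d, has θ = 32.2, so 1/(1+θ) gives 3.02%. That neighbour flask holds more starting material than that figure, 4.11%, and its partner share stands below its share of starting material, at 0.69%.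

The data were computed for an exercise, and the scatter is random.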